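**Retrosynthetic overview**
1. Target 17 has a (2R,3R,4S) all-cis 5-deoxyflavan-3-ol upper unit joined C4→C6 to (2R,3S)-catechin. It comes from 16 by hydrogenolysis (eight benzyl ethers, C8–Br), and 16 from the 2,4-cis ketone 15 by hydride reduction, which sets C3.
2. The interflavan C4–C6 bond of 15 is made from the rhodium α-keto carbenoid of 4-diazoflavan-3-one 9, in which C4, normally the nucleophilic enolate carbon, is an electrophilic enolonium-type carbon. It is attacked by the nucleophilic C6 of 13; the C4–H is delivered last, by enol ketonisation.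
3. 9 comes from flavan-3-one 7 by diazo transfer. 7 comes from aryl propargyl ether 6 by gold α-oxo-carbene cyclisation (C4–C4a bond). This is the only ring built in the route (ring C of the upper unit).
4. 6 comes from racemic acetate 4 and phenol 5 by enantioconvergent copper-catalysed propargylic etherification, which sets C2. 4 comes from aldehyde 1 and ethynyl Grignard 2.
5. 13 comes from (+)-catechin 10 by perbenzylation and C8 bromination; all aromatic rings, the lower pyran ring and its two stereocentres are bought.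

Assumption: (R,R)-Ph-pybox is taken as the ligand antipode that gives the S ether 6 in step 2; if the sense of induction is the reverse, (S,S)-Ph-pybox is used instead.

**Step 1**
Reactants: 1 3,4-bis(benzyloxy)benzaldehyde; 2 ethynylmagnesium bromide
Product: 4 rac-1-[3,4-bis(benzyloxy)phenyl]prop-2-yn-1-yl acetate, via bromomagnesium alkoxide 3 (not isolated)
Conditions: THF, 0 °C; then Ac2O, DMAP (cat.), 0 °C → rt
Reagents that add atoms: acetic anhydride, CC(=O)OC(C)=O
Why: Grignard 1,2-addition of the acetylide to the aldehyde followed by in-flask O-acetylation of the magnesium alkoxide; the carbinol centre is left racemic on purpose because step 2 is enantioconvergent.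

**Step 2**
Reactants: 4 rac-1-[3,4-bis(benzyloxy)phenyl]prop-2-yn-1-yl acetate; 5 3-(benzyloxy)phenol
Product: 6 (S)-1,2-bis(benzyloxy)-4-{1-[3-(benzyloxy)phenoxy]prop-2-yn-1-yl}benzene
Conditions: (CuOTf)2·C6H6 (5 mol % Cu), (R,R)-Ph-pybox (10 mol %), i-Pr2NEt, PhMe, −10 °C
Reagents that add atoms: none
Why: Copper-catalysed enantioselective propargylic etherification (Nishibayashi type), in which both enantiomers of 4 ionise through the copper acetylide to one planar copper allenylidene and the pybox ligand directs phenol O-attack to one face, setting the future C2 (S in 6, R after ring closure, same spatial arrangement).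

**Step 3**
Reactants: 6 (S)-1,2-bis(benzyloxy)-4-{1-[3-(benzyloxy)phenoxy]prop-2-yn-1-yl}benzene
Product: 7 (2R)-7-(benzyloxy)-2-[3,4-bis(benzyloxy)phenyl]chroman-3-one
Conditions: [(Me4tBuXPhos)Au]NTf2 (5 mol %), 8-methylquinoline N-oxide (1.5 equiv, slow addition), ClCH2CH2Cl, rt
Reagents that add atoms: 8-methylquinoline N-oxide, Cc1cccc2ccc[n+]([O-])c12
Why: Gold-catalysed alkyne oxidation (Zhang chroman-3-one synthesis), in which the N-oxide delivers O to the internal alkyne carbon and the resulting α-oxo gold carbene, an electrophilic α-keto carbon, is trapped Friedel–Crafts-fashion by the aryl ether ring para to its OBn group, closing ring C without touching the C2 stereocentre.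

**Step 4**
Reactants: 7 (2R)-7-(benzyloxy)-2-[3,4-bis(benzyloxy)phenyl]chroman-3-one
Product: 9 (2R)-7-(benzyloxy)-2-[3,4-bis(benzyloxy)phenyl]-4-diazochroman-3-one, via trifluoroacetyl ketone 8 (not isolated)
Conditions: LiN(SiMe3)2, THF, −78 °C; CF3CO2CH2CF3, −78 °C; aq. HCl work-up; then MsN3, Et3N, H2O, MeCN, rt
Reagents that add atoms: methanesulfonyl azide, CS(=O)(=O)N=[N+]=[N-]; 2,2,2-trifluoroethyl trifluoroacetate, O=C(OCC(F)(F)F)C(F)(F)F (its CF3CO group is carried only by 8)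
Why: Danheiser detrifluoroacetylative diazo transfer, in which kinetic deprotonation at the less hindered benzylic C4 methylene (not the tertiary C2–H) and C-trifluoroacetylation activate C4 for diazo transfer under mild Et3N conditions, so C2 keeps its configuration.

**Step 5**
Reactants: 10 (+)-catechin
Product: 12 (2R,3S)-3,5,7-tris(benzyloxy)-2-[3,4-bis(benzyloxy)phenyl]chromane, via tetra-O-benzylcatechin 11 (not isolated)
Conditions: BnBr (4.4 equiv), K2CO3, DMF, 0 °C → rt; then NaH, BnBr (1.5 equiv), Bu4NI (cat.), 0 °C → rt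
Reagents that add atoms: benzyl bromide, BrCc1ccccc1
Why: Two-stage Williamson etherification in one flask, the four phenols first under mild carbonate conditions (no free phenoxide left to epimerise C2) and then the secondary 3-OH through its sodium alkoxide; no stereocentre is touched.

**Step 6**
Reactants: 12 (2R,3S)-3,5,7-tris(benzyloxy)-2-[3,4-bis(benzyloxy)phenyl]chromane
Product: 13 (2R,3S)-3,5,7-tris(benzyloxy)-2-[3,4-bis(benzyloxy)phenyl]-8-bromochromane
Conditions: NBS (1.05 equiv), CH2Cl2, −78 → 0 °C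
Reagents that add atoms: N-bromosuccinimide, O=C1CCC(=O)N1Br
Why: Electrophilic aromatic bromination, which in 5,7-di-O-benzylflavans goes selectively to C8 and so leaves C6 as the only nucleophilic ring A position for step 7.

**Step 7**
Reactants: 9 (2R)-7-(benzyloxy)-2-[3,4-bis(benzyloxy)phenyl]-4-diazochroman-3-one; 13 (2R,3S)-3,5,7-tris(benzyloxy)-2-[3,4-bis(benzyloxy)phenyl]-8-bromochromane
Product: 15 (2R,4S)-7-(benzyloxy)-2-[3,4-bis(benzyloxy)phenyl]-4-[(2R,3S)-3,5,7-tris(benzyloxy)-2-[3,4-bis(benzyloxy)phenyl]-8-bromochroman-6-yl]chroman-3-one, via enol 14 (not isolated)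
Conditions: Rh2(OAc)4 (2 mol %), 13 (1.5 equiv), 4 Å MS, CH2Cl2, 0 °C → rt, slow addition of 9; then AcOH (1 equiv), −40 → 0 °C
Reagents that add atoms: none
Why: Proposed new method: Rh2(OAc)4 converts the diazo carbon C4 into an electrophilic α-keto carbenoid (an enolonium-type carbon where the ketone would normally be nucleophilic), the electron-rich C6 of 13 (C8 blocked, no free OH) attacks it, the arenium/rhodium enolate collapses to enol 14, and ketonisation by axial protonation of C4 on the face away from the 2-aryl group leaves the new aryl group equatorial and cis to it (4S); the closest known reactions are dirhodium-carbenoid C–H arylations of 1,3,5-trimethoxybenzene with cyclic α-aryl-α-diazo carbonyl compounds and enol-mediated carbenoid X–H insertions.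

**Step 8**
Reactants: 15 (2R,4S)-7-(benzyloxy)-2-[3,4-bis(benzyloxy)phenyl]-4-[(2R,3S)-3,5,7-tris(benzyloxy)-2-[3,4-bis(benzyloxy)phenyl]-8-bromochroman-6-yl]chroman-3-one
Product: 16 (2R,3R,4S)-7-(benzyloxy)-2-[3,4-bis(benzyloxy)phenyl]-4-[(2R,3S)-3,5,7-tris(benzyloxy)-2-[3,4-bis(benzyloxy)phenyl]-8-bromochroman-6-yl]chroman-3-ol
Conditions: LiBH(s-Bu)3 (1.5 equiv), LiBr, THF, −78 °C; then H2O
Reagents that add atoms: none
Why: Substrate-controlled ketone reduction by a bulky trialkylborohydride, whose equatorial attack on the face opposite the two cis aryl groups gives the axial 3R alcohol cis to both (2,3-cis-3,4-cis), as in the known reduction of flavan-3-ones to epicatechin-type alcohols.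

**Step 9**
Reactants: 16 (2R,3R,4S)-7-(benzyloxy)-2-[3,4-bis(benzyloxy)phenyl]-4-[(2R,3S)-3,5,7-tris(benzyloxy)-2-[3,4-bis(benzyloxy)phenyl]-8-bromochroman-6-yl]chroman-3-ol
Product: 17 (2R,3R,4S)-2-(3,4-dihydroxyphenyl)-4-[(2R,3S)-2-(3,4-dihydroxyphenyl)-3,5,7-trihydroxychroman-6-yl]chroman-3,7-diol
Conditions: H2 (1 atm), Pd(OH)2/C, Et3N (2 equiv), THF/MeOH/H2O, rt
Reagents that add atoms: none
Why: Catalytic hydrogenolysis cleaves the eight benzyl ethers and the C8–Br bond in one operation (Et3N traps HBr) and touches no stereocentre.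

**Compound list**
1 | 3,4-bis(benzyloxy)benzaldehyde | O=Cc1ccc(OCc2ccccc2)c(OCc2ccccc2)c1 | starting material
2 | ethynylmagnesium bromide | C#C[Mg]Br | starting material
3 | bromomagnesium 1-[3,4-bis(benzyloxy)phenyl]prop-2-yn-1-olate (racemic) | C#CC(O[Mg]Br)c1ccc(OCc2ccccc2)c(OCc2ccccc2)c1 | intermediate
4 | rac-1-[3,4-bis(benzyloxy)phenyl]prop-2-yn-1-yl acetate | C#CC(OC(C)=O)c1ccc(OCc2ccccc2)c(OCc2ccccc2)c1 | intermediate
5 | 3-(benzyloxy)phenol | Oc1cccc(OCc2ccccc2)c1 | starting material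
6 | (S)-1,2-bis(benzyloxy)-4-{1-[3-(benzyloxy)phenoxy]prop-2-yn-1-yl}benzene | C#C[C@H](Oc1cccc(OCc2ccccc2)c1)c1ccc(OCc2ccccc2)c(OCc2ccccc2)c1 | intermediate
7 | (2R)-7-(benzyloxy)-2-[3,4-bis(benzyloxy)phenyl]chroman-3-one | O=C1Cc2ccc(OCc3ccccc3)cc2O[C@@H]1c1ccc(OCc2ccccc2)c(OCc2ccccc2)c1 | intermediate
8 | (2R)-7-(benzyloxy)-2-[3,4-bis(benzyloxy)phenyl]-4-(trifluoroacetyl)chroman-3-one (enolised, C4 not defined) | O=C1C(C(=O)C(F)(F)F)c2ccc(OCc3ccccc3)cc2O[C@@H]1c1ccc(OCc2ccccc2)c(OCc2ccccc2)c1 | intermediate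
9 | (2R)-7-(benzyloxy)-2-[3,4-bis(benzyloxy)phenyl]-4-diazochroman-3-one | O=C1C(=[N+]=[N-])c2ccc(OCc3ccccc3)cc2O[C@@H]1c1ccc(OCc2ccccc2)c(OCc2ccccc2)c1 | intermediate
10 | (+)-catechin, (2R,3S)-2-(3,4-dihydroxyphenyl)chroman-3,5,7-triol | O[C@H]1Cc2c(O)cc(O)cc2O[C@@H]1c1ccc(O)c(O)c1 | starting material
11 | (2R,3S)-5,7-bis(benzyloxy)-2-[3,4-bis(benzyloxy)phenyl]chroman-3-ol | O[C@H]1Cc2c(OCc3ccccc3)cc(OCc3ccccc3)cc2O[C@@H]1c1ccc(OCc2ccccc2)c(OCc2ccccc2)c1 | intermediate
12 | (2R,3S)-3,5,7-tris(benzyloxy)-2-[3,4-bis(benzyloxy)phenyl]chromane | O(Cc1ccccc1)[C@H]1Cc2c(OCc3ccccc3)cc(OCc3ccccc3)cc2O[C@@H]1c1ccc(OCc2ccccc2)c(OCc2ccccc2)c1 | intermediate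
13 | (2R,3S)-3,5,7-tris(benzyloxy)-2-[3,4-bis(benzyloxy)phenyl]-8-bromochromane | O(Cc1ccccc1)[C@H]1Cc2c(OCc3ccccc3)cc(OCc3ccccc3)c(Br)c2O[C@@H]1c1ccc(OCc2ccccc2)c(OCc2ccccc2)c1 | intermediate
14 | (2R)-7-(benzyloxy)-2-[3,4-bis(benzyloxy)phenyl]-4-[(2R,3S)-3,5,7-tris(benzyloxy)-2-[3,4-bis(benzyloxy)phenyl]-8-bromochroman-6-yl]-2H-chromen-3-ol | O(Cc3ccccc3)c1ccc2c(c1)O[C@H](c1ccc(OCc3ccccc3)c(OCc3ccccc3)c1)C(O)=C2c1c(OCc3ccccc3)c(Br)c2c(c1OCc3ccccc3)C[C@H](OCc3ccccc3)[C@@H](c1ccc(OCc3ccccc3)c(OCc3ccccc3)c1)O2 | intermediate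
15 | (2R,4S)-7-(benzyloxy)-2-[3,4-bis(benzyloxy)phenyl]-4-[(2R,3S)-3,5,7-tris(benzyloxy)-2-[3,4-bis(benzyloxy)phenyl]-8-bromochroman-6-yl]chroman-3-one | O(Cc3ccccc3)c1ccc2c(c1)O[C@H](c1ccc(OCc3ccccc3)c(OCc3ccccc3)c1)C(=O)[C@@H]2c1c(OCc3ccccc3)c(Br)c2c(c1OCc3ccccc3)C[C@H](OCc3ccccc3)[C@@H](c1ccc(OCc3ccccc3)c(OCc3ccccc3)c1)O2 | intermediate
16 | (2R,3R,4S)-7-(benzyloxy)-2-[3,4-bis(benzyloxy)phenyl]-4-[(2R,3S)-3,5,7-tris(benzyloxy)-2-[3,4-bis(benzyloxy)phenyl]-8-bromochroman-6-yl]chroman-3-ol | O(Cc3ccccc3)c1ccc2c(c1)O[C@H](c1ccc(OCc3ccccc3)c(OCc3ccccc3)c1)[C@H](O)[C@@H]2c1c(OCc3ccccc3)c(Br)c2c(c1OCc3ccccc3)C[C@H](OCc3ccccc3)[C@@H](c1ccc(OCc3ccccc3)c(OCc3ccccc3)c1)O2 | intermediate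
17 | (2R,3R,4S)-2-(3,4-dihydroxyphenyl)-4-[(2R,3S)-2-(3,4-dihydroxyphenyl)-3,5,7-trihydroxychroman-6-yl]chroman-3,7-diol | Oc1ccc2c(c1)O[C@H](c1ccc(O)c(O)c1)[C@H](O)[C@@H]2c1c(O)cc2c(c1O)C[C@H](O)[C@@H](c1ccc(O)c(O)c1)O2 | target

**Step count and risks**
Total steps: 9. Longest linear sequence: 7 (steps 1, 2, 3, 4, 7, 8, 9); steps 5 and 6 make the second fragment.

The step most likely to fail is step 7. The carbenoid can be lost to dimerisation or to ylide formation at a benzyl ether oxygen. If the hydrogen reaches C4 by a direct 1,2-shift instead of through enol 14, the 2,4-trans ketone results, which does not lead to the target.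

The second is step 3. Direct 6-endo hydroarylation of the very electron-rich aryl ether can outrun oxygen transfer, and the carbene can be over-oxidised. The fallback uses that hydroarylation and sets out from 6: (Ph3P)AuNTf2 (2 mol %) in CH2Cl2 gives the chromene (S)-7-(benzyloxy)-2-[3,4-bis(benzyloxy)phenyl]-2H-chromene F1. Dimethyldioxirane in acetone at −40 °C epoxidises it anti to the 2-aryl group to (2R,3S,4S)-7-(benzyloxy)-2-[3,4-bis(benzyloxy)phenyl]-3,4-epoxychromane F2. ZnI2 (cat.) in CH2Cl2 opens the epoxide at benzylic C4, and a 1,2-hydride shift (Meinwald rearrangement) gives ketone 7, rejoining before step 4.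

The third is step 2. The resorcinol-type phenol may be C-propargylated, or the electron-rich aryl acetate may give a low ee. The fallback is resolution followed by SN2 etherification and sets out from 4: lipase B from Candida antarctica in phosphate buffer/t-BuOMe hydrolyses the fast-reacting R acetate to the alcohol (R)-1-[3,4-bis(benzyloxy)phenyl]prop-2-yn-1-ol F3, and the slow S acetate is recovered. Mitsunobu reaction of F3 with 5 (PPh3, DIAD, PhMe, −20 °C) inverts the carbinol centre and gives ether 6, rejoining before step 3.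

**Further compounds**
F1 | step 3 | (S)-7-(benzyloxy)-2-[3,4-bis(benzyloxy)phenyl]-2H-chromene | C1=Cc2ccc(OCc3ccccc3)cc2O[C@@H]1c1ccc(OCc2ccccc2)c(OCc2ccccc2)c1
F2 | step 3 | (2R,3S,4S)-7-(benzyloxy)-2-[3,4-bis(benzyloxy)phenyl]-3,4-epoxychromane (epoxide trans to the 2-aryl group) | O(Cc3ccccc3)c1ccc2c(c1)O[C@H](c1ccc(OCc3ccccc3)c(OCc3ccccc3)c1)[C@H]4O[C@@H]24
F3 | step 2 | (R)-1-[3,4-bis(benzyloxy)phenyl]prop-2-yn-1-ol | C#C[C@@H](O)c1ccc(OCc2ccccc2)c(OCc2ccccc2)c1
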